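I decide to judge this row by one number: how much [target] a flask can hold while substrate is still present.

| flask | substrate | reagent | free catalyst | remark | time |
|---|---|---|---|---|---|
| autumn | 0.10 M | 2.7 M | 26 mM | run made earlier |  |
| midnight | 0.10 M | 1.8 M | 13 mM | run made earlier |  |
| alder | 0.10 M | 1.80 M | 26 mM |  | 12 h |
| ash | 0.20 M | 1.80 M | 26 mM |  | 12 h |
| maple | 0.40 M | 1.80 M | 26 mM |  | 12 h |
| birch | 0.80 M | 1.80 M | 26 mM |  | 12 h |
| elm | 1.5 M | 1.80 M | 26 mM |  | 12 h |

| run | time / h | target / % |
|---|---|---|
| autumn | 1.00 | 51.0 |
| autumn | 2.00 | 75.8 |
| autumn | 3.00 | 84.1 |
| autumn | 4.00 | 86.7 |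
| midnight | 0.500 | 8.6 |
| midnight | 1.33 | 28.3 |
| midnight | 2.50 | 48.7 |
| midnight | 4.00 | 61.9 |

(each reading ± 0.5 percentage points)

- "hardly changes" means that all values lie within two and a half points (for a concentration: within two and a half percent of the largest)

- [target] at the end for alder, ash, maple, birch, elm, in this order
- how that number moves from the first to the last of them (falls all the way / hardly changes / rises all the way / rises, then falls / falls, then rises)

Autumn's hourly gains shrink from 8.3 percentage points to 2.6 points, so I extend them geometrically to a level of 87.9 % of the charge, which is 0.0879 M. I suppose that this shortfall is a loss in which substrate consumes target.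

Now I freeze reagent and catalyst. Making is then pseudo-first-order in substrate, and the loss is first order in substrate and in [target], so substrate cancels from their ratio. What remains is a ceiling, the [target] at which the loss equals the making. For a small shortfall, the shortfall is [target] squared over the ceiling, so autumn's ceiling is 0.638 M.

Autumn carries 3.00 times midnight's product of catalyst and reagent. It reaches 51.0 % in 1.00 h, while midnight has 48.7 % at 2.50 h. Both settings differ between these two runs, so they do not part catalyst from reagent, and I assume that making follows that product. At 1.80 M reagent and 26 mM catalyst, the ceiling for this row is 0.425 M, the [target] where loss and making balance.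

Each unit of substrate used then yields (ceiling minus [target]) over (ceiling plus [target]), so my curve starts with slope one. Integrated, it reaches 0.212 M at a charge of 0.377 M, near maple. It reaches 0.319 M at 0.860 M, near birch, and then it flattens towards the ceiling. With reagent frozen, my own row therefore rises and bends over.

The forecast gives 0.088 M, 0.176 M, 0.35 M, 0.7 M and 1.26 M, and its shape is rises all the way. Its ground is “Yield stays about 88% of charge”. Its elm value stands far above my ceiling.

The flask gives 0.0858 M, 0.148 M, 0.225 M, 0.275 M and 0.255 M. The shape is rises, then falls, and the row turns at 0.92 M.

    substrate + free catalyst ⇌ free catalyst + open intermediate (K = 0.630, k = 0.0250 M⁻¹ s⁻¹)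
    free catalyst + open intermediate ⇌ catalyst intermediate (K = 11.0 M⁻¹, k = 0.300 M⁻¹ s⁻¹)
    reagent + catalyst intermediate → free catalyst + target (k = 0.00180 M⁻¹ s⁻¹)
    substrate + target → side product (k = 5.30 × 10⁻⁴ M⁻¹ s⁻¹)

The largest single effect on elm is the step in which substrate consumes target: with that step taken away, elm reaches 1.30 M. With reagent held at its charge, elm reaches 0.328 M, less than the ceiling of 0.425 M. On alder, the shortfall rule gives 0.0173 M, and the charge less the target is 0.0142 M.

Readings and results are calculated with constants of no real substance, noise included.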